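**Retrosynthetic overview**

1. Target 26 is cut back first at its protecting groups (three benzyl ethers on ring A, an ethyl ether on B2), then at the B3–propanoyl bond (Friedel–Crafts) and at the ring A–butanoyl bond (aryllithium from a ring A bromide plus a Weinreb amide).
2. Ring B is then dismantled by a cyclobutenone/ynol ether benzannulation across B4–B5, B6–B1 and B3–B4, leaving a 2-(arylmethyl)-3-ethoxycyclobutenone and 1-methoxypropyne.
3. The feature that allows this lies in ring B (B1 bridge carbon, B2 OH, B3 propanoyl, B4 OH, B5 CH3, B6 OCH3): the single methyl ether B6 lies between the C-methyl carbon B5 and the bridge-bearing B1, beside the hydroxylated B4. B5/B6 are therefore the two alkyne carbons of MeC≡COMe set between a ketene carbonyl carbon (B4) and its α-carbon (B1), and the three oxygens emerge as OH, OEt and OMe.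
4. The cyclobutenone comes from ketene and ArCH2C≡COEt, the alkyne from a ring A benzylic bromide and lithium ethoxyacetylide, and ring A from 2,4,6-trihydroxytoluene (formylation, bromination, benzylation).
5. Ring order: ring A is bought as an arene, the four-membered ring is made in step 7, and ring B is the only six-membered ring that is built, in step 9.

Key step: step 9

Remark: ring A is the butanoyl-bearing ring. Ketene is taken as a gas stream generated by pyrolysis of acetone just before use. Compounds 16 and 23 are racemic and transient; the target has no stereocenter.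

**Route**

Step 1
Reactants: 1 2,4,6-trihydroxytoluene
Product: 3 2,4,6-trihydroxy-3-methylbenzaldehyde, via aryl iminium chloride 2 (not isolated)
Conditions: POCl3, DMF, EtOAc, 0 °C → rt; then H2O, 50 °C
Reagents that add atoms: N,N-dimethylformamide CN(C)C=O; water O
Why: Vilsmeier–Haack formylation at one of the two equivalent free ring carbons should stop after one formyl group because the first deactivates the ring, and hydrolysis of iminium salt 2 releases the aldehyde.

Step 2
Reactants: 3 2,4,6-trihydroxy-3-methylbenzaldehyde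
Product: 4 3-bromo-2,4,6-trihydroxy-5-methylbenzaldehyde
Conditions: NBS (1.0 equiv), THF, −20 → 0 °C
Reagents that add atoms: N-bromosuccinimide O=C1CCC(=O)N1Br
Why: Electrophilic aromatic bromination should take the single remaining ring C–H (ortho/para to three hydroxyls), which blocks that carbon against C-benzylation in step 3 and installs the later lithiation handle.

Step 3
Reactants: 4 3-bromo-2,4,6-trihydroxy-5-methylbenzaldehyde
Product: 5 2,4,6-tris(benzyloxy)-3-bromo-5-methylbenzaldehyde
Conditions: BnBr (3.6 equiv), K2CO3, DMF, 60 °C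
Reagents that add atoms: benzyl bromide BrCc1ccccc1
Why: Williamson etherification should give the tris-ether because the hexasubstituted ring offers no aromatic C–H for C-benzylation and the formyl group lowers the carbon nucleophilicity of the phenoxides.

Step 4
Reactants: 5 2,4,6-tris(benzyloxy)-3-bromo-5-methylbenzaldehyde
Product: 6 [2,4,6-tris(benzyloxy)-3-bromo-5-methylphenyl]methanol
Conditions: NaBH4, THF–MeOH, 0 °C
Reagents that add atoms: none
Why: Borohydride reduction of the aryl aldehyde to the benzylic alcohol is chemoselective and leaves the aryl bromide and the benzyl ethers untouched.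

Step 5
Reactants: 6 [2,4,6-tris(benzyloxy)-3-bromo-5-methylphenyl]methanol
Product: 7 1,3,5-tris(benzyloxy)-2-bromo-4-(bromomethyl)-6-methylbenzene
Conditions: PBr3 (0.4 equiv), CH2Cl2, 0 °C; NaHCO3 wash, used crude at once
Reagents that add atoms: phosphorus tribromide BrP(Br)Br
Why: PBr3 converts the benzylic alcohol into the bromide by substitution on the alkyl phosphite, and the three twisted, doubly flanked benzyloxy groups and the ring bromine should damp ionisation enough for immediate use of the crude bromide.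

Step 6
Reactants: 7 1,3,5-tris(benzyloxy)-2-bromo-4-(bromomethyl)-6-methylbenzene; 8 ethoxyacetylene
Product: 10 1,3,5-tris(benzyloxy)-2-bromo-4-(3-ethoxyprop-2-yn-1-yl)-6-methylbenzene, via lithium ethoxyacetylide 9 (not isolated)
Conditions: 8, n-BuLi, THF, −78 °C; then 7, DMPU, −78 → 0 °C; NaHCO3 work-up, Et3N-deactivated silica
Reagents that add atoms: none
Why: SN2 alkylation of a lithium alkoxyacetylide by a benzylic bromide in THF/DMPU is an established entry to 1-alkoxy-1-alkynes, and the acetylide does not exchange with the aryl bromide.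

Step 7
Reactants: 10 1,3,5-tris(benzyloxy)-2-bromo-4-(3-ethoxyprop-2-yn-1-yl)-6-methylbenzene
Product: 11 2-{[2,4,6-tris(benzyloxy)-3-bromo-5-methylphenyl]methyl}-3-ethoxycyclobut-2-en-1-one
Conditions: ketene (gas stream, excess), CH2Cl2, 0 °C → rt; neutral alumina
Reagents that add atoms: ketene C=C=O
Why: The [2+2] cycloaddition of ketene with a 1-alkoxyalkyne gives 3-alkoxycyclobutenones, and the nucleophilic benzyl-bearing alkyne carbon bonds to the ketene carbonyl carbon so that OEt ends on C3 and the arylmethyl group on C2.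

Step 8
Reactants: 12 chloroacetaldehyde dimethyl acetal
Product: 14 1-methoxyprop-1-yne, via sodium methoxyacetylide 13 (not isolated)
Conditions: NaNH2 (3 equiv), liquid NH3, −33 °C; then MeI, −33 °C; distillation
Reagents that add atoms: iodomethane CI
Why: Double elimination from the chloroacetal by NaNH2 gives the sodium alkoxyacetylide, which is C-methylated in the same flask (acetylide alkylation), the standard preparation of 1-alkoxy-1-alkynes.

Step 9
Reactants: 11 2-{[2,4,6-tris(benzyloxy)-3-bromo-5-methylphenyl]methyl}-3-ethoxycyclobut-2-en-1-one; 14 1-methoxyprop-1-yne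
Product: 19 4-{[2,4,6-tris(benzyloxy)-3-bromo-5-methylphenyl]methyl}-5-ethoxy-3-methoxy-2-methylphenol, via vinylketene 15 (not isolated), via vinylcyclobutenone 16 (not isolated), via dienylketene 17 (not isolated), via cyclohexadienone 18 (not isolated)
Conditions: 14 (3 equiv), toluene, sealed tube, 80 → 110 °C; then K2CO3, MeOH, rt
Reagents that add atoms: none
Why: Conrotatory four-electron electrocyclic opening of cyclobutenone 11 gives vinylketene 15, whose carbonyl carbon is attacked by the methyl-bearing carbon of ynol ether 14 in a ketene–alkyne [2+2] cycloaddition to give the racemic 4-vinylcyclobutenone 16 (bonds B4–B5 and B6–B1). A second four-electron opening gives dienylketene 17, and ring B closes by thermal disrotatory six-electron electrocyclization between the ketene carbon and the terminal CH2 (bond B3–B4) to cyclohexadienone 18, which tautomerizes to phenol 19. The closest known reaction type is the Danheiser benzannulation of cyclobutenones with alkoxyalkynes, and thermal opening of 3-ethoxycyclobutenones to vinylketenes is known from their use as acetoacetylating agents, although such a vinylogous ester is a less explored vinylketene source in this benzannulation. No stereocenter survives: the quaternary carbon of 16 is transient, and because the opening of 16 is reversible the material should funnel through the dienylketene isomer with the ketene and ethoxyvinyl groups cis. The selectivity needed is the regiochemistry of the [2+2], and it is secured by the polarization of the ynol ether, which puts OMe on B6 between the B5 methyl and B1 and leaves the ketene oxygen as the free B4 hydroxyl. The three ring B oxygens thus arrive differentiated (OH, OEt, OMe), and B3 is the only unsubstituted carbon.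

Step 10
Reactants: 19 4-{[2,4,6-tris(benzyloxy)-3-bromo-5-methylphenyl]methyl}-5-ethoxy-3-methoxy-2-methylphenol; 20 N-methoxy-N-methylbutanamide
Product: 24 1-{2,4,6-tris(benzyloxy)-3-[(6-ethoxy-4-hydroxy-2-methoxy-3-methylphenyl)methyl]-5-methylphenyl}butan-1-one, via sodium phenoxide 21 (not isolated), via aryllithium 22 (not isolated), via tetrahedral adduct 23 (not isolated)
Conditions: NaH, THF, 0 °C; t-BuLi (2.2 equiv), −78 °C; 20, −78 → 0 °C; aq NH4Cl
Reagents that add atoms: none
Why: With the phenol masked as its sodium salt, bromine–lithium exchange at −78 °C gives aryllithium 22, and the Weinreb ketone synthesis stops at chelate 23, so the ketone should form without over-addition.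

Step 11
Reactants: 24 1-{2,4,6-tris(benzyloxy)-3-[(6-ethoxy-4-hydroxy-2-methoxy-3-methylphenyl)methyl]-5-methylphenyl}butan-1-one
Product: 25 1-{2,4,6-tris(benzyloxy)-3-[(2-ethoxy-4-hydroxy-6-methoxy-5-methyl-3-propanoylphenyl)methyl]-5-methylphenyl}butan-1-one
Conditions: EtCO2H, (CF3CO)2O, CH2Cl2, 0 °C → rt; then K2CO3, MeOH, rt
Reagents that add atoms: propanoic acid CCC(=O)O
Why: Friedel–Crafts acylation by the mixed propanoic trifluoroacetic anhydride should go to B3, the only unsubstituted carbon of rings A and B and ortho to both the phenol and the ethoxy group, under acid mild enough for the benzyl ethers, and the methanolysis returns any O-acylated phenol.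

Step 12
Reactants: 25 1-{2,4,6-tris(benzyloxy)-3-[(2-ethoxy-4-hydroxy-6-methoxy-5-methyl-3-propanoylphenyl)methyl]-5-methylphenyl}butan-1-one
Product: 26 1-{3-[(2,4-dihydroxy-6-methoxy-5-methyl-3-propanoylphenyl)methyl]-2,4,6-trihydroxy-5-methylphenyl}butan-1-one
Conditions: BCl3 (excess), C6HMe5, CH2Cl2, −78 → 0 °C; MeOH, then H2O
Reagents that add atoms: none
Why: BCl3 with pentamethylbenzene as cation trap cleaves the three benzyl ethers at low temperature, and on warming the B3 carbonyl holds boron on the neighbouring B2 ethoxy oxygen so that chloride removes the ethyl group (chelation-assisted dealkylation), while the B6 methyl ether, which has no adjacent carbonyl or oxygen, should be spared.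

**Compound list**

1 | 2,4,6-trihydroxytoluene | Cc1c(O)cc(O)cc1O | starting material
2 | [(2,4,6-trihydroxy-3-methylphenyl)methylidene]dimethylammonium chloride | C[N+](C)=Cc1c(O)c(C)c(O)cc1O.[Cl-] | intermediate
3 | 2,4,6-trihydroxy-3-methylbenzaldehyde | O=Cc1c(O)c(C)c(O)cc1O | intermediate
4 | 3-bromo-2,4,6-trihydroxy-5-methylbenzaldehyde | O=Cc1c(O)c(C)c(O)c(Br)c1O | intermediate
5 | 2,4,6-tris(benzyloxy)-3-bromo-5-methylbenzaldehyde | O=Cc1c(OCc2ccccc2)c(C)c(OCc2ccccc2)c(Br)c1OCc1ccccc1 | intermediate
6 | [2,4,6-tris(benzyloxy)-3-bromo-5-methylphenyl]methanol | OCc1c(OCc2ccccc2)c(C)c(OCc2ccccc2)c(Br)c1OCc1ccccc1 | intermediate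
7 | 1,3,5-tris(benzyloxy)-2-bromo-4-(bromomethyl)-6-methylbenzene | BrCc1c(OCc2ccccc2)c(C)c(OCc2ccccc2)c(Br)c1OCc1ccccc1 | intermediate
8 | ethoxyacetylene | CCOC#C | starting material
9 | lithium ethoxyacetylide | CCOC#C[Li] | intermediate
10 | 1,3,5-tris(benzyloxy)-2-bromo-4-(3-ethoxyprop-2-yn-1-yl)-6-methylbenzene | CCOC#CCc1c(OCc2ccccc2)c(C)c(OCc2ccccc2)c(Br)c1OCc1ccccc1 | intermediate
11 | 2-{[2,4,6-tris(benzyloxy)-3-bromo-5-methylphenyl]methyl}-3-ethoxycyclobut-2-en-1-one | CCOC1=C(Cc2c(OCc3ccccc3)c(C)c(OCc3ccccc3)c(Br)c2OCc2ccccc2)C(=O)C1 | intermediate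
12 | chloroacetaldehyde dimethyl acetal (2-chloro-1,1-dimethoxyethane) | COC(CCl)OC | starting material
13 | sodium methoxyacetylide | COC#C[Na] | intermediate
14 | 1-methoxyprop-1-yne | COC#CC | intermediate
15 | 2-{[2,4,6-tris(benzyloxy)-3-bromo-5-methylphenyl]methyl}-3-ethoxybuta-1,3-dien-1-one | C=C(OCC)C(Cc1c(OCc2ccccc2)c(C)c(OCc2ccccc2)c(Br)c1OCc1ccccc1)=C=O | intermediate
16 | rac-4-{[2,4,6-tris(benzyloxy)-3-bromo-5-methylphenyl]methyl}-4-(1-ethoxyethenyl)-3-methoxy-2-methylcyclobut-2-en-1-one | O=C4C(C)=C(OC)C4(Cc1c(OCc2ccccc2)c(C)c(OCc2ccccc2)c(Br)c1OCc1ccccc1)C(OCC)=C | intermediate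
17 | (3E)-4-{[2,4,6-tris(benzyloxy)-3-bromo-5-methylphenyl]methyl}-5-ethoxy-3-methoxy-2-methylhexa-1,3,5-trien-1-one | O=C=C(C)/C(OC)=C(Cc1c(OCc2ccccc2)c(C)c(OCc2ccccc2)c(Br)c1OCc1ccccc1)\C(OCC)=C | intermediate
18 | 4-{[2,4,6-tris(benzyloxy)-3-bromo-5-methylphenyl]methyl}-5-ethoxy-3-methoxy-2-methylcyclohexa-2,4-dien-1-one | O=C1CC(OCC)=C(Cc2c(OCc3ccccc3)c(C)c(OCc3ccccc3)c(Br)c2OCc2ccccc2)C(OC)=C1C | intermediate
19 | 4-{[2,4,6-tris(benzyloxy)-3-bromo-5-methylphenyl]methyl}-5-ethoxy-3-methoxy-2-methylphenol | Cc1c(O)cc(OCC)c(Cc2c(OCc3ccccc3)c(C)c(OCc3ccccc3)c(Br)c2OCc2ccccc2)c1OC | intermediate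
20 | N-methoxy-N-methylbutanamide | CCCC(=O)N(C)OC | starting material
21 | sodium 4-{[2,4,6-tris(benzyloxy)-3-bromo-5-methylphenyl]methyl}-5-ethoxy-3-methoxy-2-methylphenolate | Cc1c(O[Na])cc(OCC)c(Cc2c(OCc3ccccc3)c(C)c(OCc3ccccc3)c(Br)c2OCc2ccccc2)c1OC | intermediate
22 | sodium 4-{[2,4,6-tris(benzyloxy)-3-lithio-5-methylphenyl]methyl}-5-ethoxy-3-methoxy-2-methylphenolate | Cc1c(O[Na])cc(OCC)c(Cc2c(OCc3ccccc3)c(C)c(OCc3ccccc3)c([Li])c2OCc2ccccc2)c1OC | intermediate
23 | rac-lithium 1-{2,4,6-tris(benzyloxy)-3-[(6-ethoxy-2-methoxy-3-methyl-4-sodiooxyphenyl)methyl]-5-methylphenyl}-1-[methoxy(methyl)amino]butan-1-olate | CCCC(O[Li])(N(C)OC)c1c(OCc2ccccc2)c(C)c(OCc2ccccc2)c(Cc2c(OCC)cc(O[Na])c(C)c2OC)c1OCc1ccccc1 | intermediate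
24 | 1-{2,4,6-tris(benzyloxy)-3-[(6-ethoxy-4-hydroxy-2-methoxy-3-methylphenyl)methyl]-5-methylphenyl}butan-1-one | CCCC(=O)c1c(OCc2ccccc2)c(C)c(OCc2ccccc2)c(Cc2c(OCC)cc(O)c(C)c2OC)c1OCc1ccccc1 | intermediate
25 | 1-{2,4,6-tris(benzyloxy)-3-[(2-ethoxy-4-hydroxy-6-methoxy-5-methyl-3-propanoylphenyl)methyl]-5-methylphenyl}butan-1-one | CCCC(=O)c1c(OCc2ccccc2)c(C)c(OCc2ccccc2)c(Cc2c(OCC)c(C(=O)CC)c(O)c(C)c2OC)c1OCc1ccccc1 | intermediate
26 | 1-{3-[(2,4-dihydroxy-6-methoxy-5-methyl-3-propanoylphenyl)methyl]-2,4,6-trihydroxy-5-methylphenyl}butan-1-one | CCCC(=O)c1c(O)c(C)c(O)c(Cc2c(O)c(C(=O)CC)c(O)c(C)c2OC)c1O | target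

**Count and risks**

Total: 12 steps. Longest linear sequence: 11 steps (steps 1–7 and 9–12); step 8 is a one-step branch.

Steps most likely to fail:

Step 9. The vinylogous-ester cyclobutenone may open so slowly that the volatile ynol ether decomposes first. The vinylketene may also dimerise or acylate the product phenol before the crowded [2+2] takes place. The fallback sets out from 7 and comes back at 19, and it also bypasses steps 6 and 7. It makes vinylketene 15 by photochemical Wolff rearrangement instead of by cyclobutenone opening. Bromide 7 alkylates the lithium enolate of N-methoxy-N-methylacetamide (LiN(i-Pr)2, THF, −78 °C) to give N-methoxy-N-methyl-3-[2,4,6-tris(benzyloxy)-3-bromo-5-methylphenyl]propanamide F1. 1-Ethoxyvinyllithium (ethyl vinyl ether, t-BuLi, THF, −78 °C) converts this into 5-[2,4,6-tris(benzyloxy)-3-bromo-5-methylphenyl]-2-ethoxypent-1-en-3-one F2. Detrifluoroacetylative diazo transfer (LiN(SiMe3)2, CF3CO2CH2CF3, −78 °C; then MsN3, Et3N, H2O, MeCN) passes through 4-{[2,4,6-tris(benzyloxy)-3-bromo-5-methylphenyl]methyl}-2-ethoxy-6,6,6-trifluorohex-1-ene-3,5-dione F3 to 4-diazo-2-ethoxy-5-[2,4,6-tris(benzyloxy)-3-bromo-5-methylphenyl]pent-1-en-3-one F4. Irradiation of F4 (λ > 300 nm, CH2Cl2, rt) with excess 14, then heating at 80 °C, should give 15 by migration of the 1-ethoxyvinyl group, and the same cascade leads to 19.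

Step 11. O-acylation of the phenol may outrun C-acylation and deactivate ring B. The acid released may also start to cleave benzyl ethers or provoke ipso attack at B1 with loss of the ring A benzyl unit. The fallback sets out from 24 and comes back at 26. Hydrogenolysis (H2, 10% Pd/C, EtOAc–MeOH, rt) removes the benzyl groups first and gives 1-{3-[(6-ethoxy-4-hydroxy-2-methoxy-3-methylphenyl)methyl]-2,4,6-trihydroxy-5-methylphenyl}butan-1-one F5. Classical Friedel–Crafts acylation (EtCOCl, AlCl3, CH2Cl2–PhNO2, 0 °C → rt; K2CO3, MeOH work-up) then acylates B3, the only free ring carbon, to give 1-{3-[(2-ethoxy-4-hydroxy-6-methoxy-5-methyl-3-propanoylphenyl)methyl]-2,4,6-trihydroxy-5-methylphenyl}butan-1-one F6, which is not isolated. The same AlCl3 removes its chelated ethyl group and gives 26.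

Step 7. Ketene dimerisation and hydrolytic loss of the acid-sensitive ynol ether, or of the product enol ether, may outpace the cycloaddition. The fallback sets out from 10 and comes back at 11. Dichloroketene made in the flask (Cl3CCOCl, Zn–Cu couple, Et2O–DME, rt) adds to 10 with the same regiochemistry to give 2-{[2,4,6-tris(benzyloxy)-3-bromo-5-methylphenyl]methyl}-4,4-dichloro-3-ethoxycyclobut-2-en-1-one F7. Zinc dust (AcOH–TMEDA, EtOH, 0 °C → rt) then removes both chlorines and gives 11.

**Further compounds**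

F1 | step 9 | N-methoxy-N-methyl-3-[2,4,6-tris(benzyloxy)-3-bromo-5-methylphenyl]propanamide | CON(C)C(=O)CCc1c(OCc2ccccc2)c(C)c(OCc2ccccc2)c(Br)c1OCc1ccccc1
F2 | step 9 | 5-[2,4,6-tris(benzyloxy)-3-bromo-5-methylphenyl]-2-ethoxypent-1-en-3-one | C=C(OCC)C(=O)CCc1c(OCc2ccccc2)c(C)c(OCc2ccccc2)c(Br)c1OCc1ccccc1
F3 | step 9 | 4-{[2,4,6-tris(benzyloxy)-3-bromo-5-methylphenyl]methyl}-2-ethoxy-6,6,6-trifluorohex-1-ene-3,5-dione | C=C(OCC)C(=O)C(Cc1c(OCc2ccccc2)c(C)c(OCc2ccccc2)c(Br)c1OCc1ccccc1)C(=O)C(F)(F)F
F4 | step 9 | 4-diazo-2-ethoxy-5-[2,4,6-tris(benzyloxy)-3-bromo-5-methylphenyl]pent-1-en-3-one | C=C(OCC)C(=O)C(=[N+]=[N-])Cc1c(OCc2ccccc2)c(C)c(OCc2ccccc2)c(Br)c1OCc1ccccc1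
F5 | step 11 | 1-{3-[(6-ethoxy-4-hydroxy-2-methoxy-3-methylphenyl)methyl]-2,4,6-trihydroxy-5-methylphenyl}butan-1-one | CCCC(=O)c1c(O)c(C)c(O)c(Cc2c(OCC)cc(O)c(C)c2OC)c1O
F6 | step 11 | 1-{3-[(2-ethoxy-4-hydroxy-6-methoxy-5-methyl-3-propanoylphenyl)methyl]-2,4,6-trihydroxy-5-methylphenyl}butan-1-one | CCCC(=O)c1c(O)c(C)c(O)c(Cc2c(OCC)c(C(=O)CC)c(O)c(C)c2OC)c1O
F7 | step 7 | 2-{[2,4,6-tris(benzyloxy)-3-bromo-5-methylphenyl]methyl}-4,4-dichloro-3-ethoxycyclobut-2-en-1-one | CCOC1=C(Cc2c(OCc3ccccc3)c(C)c(OCc3ccccc3)c(Br)c2OCc2ccccc2)C(=O)C1(Cl)Cl
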